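## Retrosynthetic overview

1. Target ⇐ bis-silylated (S)-γ-keto 2-(trimethylsilyl)ethyl ester, by one global fluoride deprotection.
2. Key disconnection is the ester C1–O bond: the (S)-ester ⇐ racemic 5-aryl-3-alkylfuran-2(5H)-one + 2-(trimethylsilyl)ethanol, by an isomerising dynamic kinetic alcoholysis in which the C–O bond formation fixes C2.
3. Butenolide ⇐ propargylic alcohol + CO (palladium cyclocarbonylation brings in C1 and closes the lactone C–O bond).
4. Propargylic alcohol ⇐ propyne (as its 1,3-dianion) + geranyl bromide + bis-silylated 2,5-dihydroxybenzaldehyde in one pot.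
5. Rings: the benzene ring is bought; the only ring made is the furanone (step 3), and it is opened again in step 4.

Assumption: commercial geranyl bromide is the (2E) isomer, so the 5E alkene of the target is bought and never touched; the target is (2S,5E).

## Route

Step 1
Reactants: 1 2,5-dihydroxybenzaldehyde; 2 chlorotriisopropylsilane
Product: 3 2,5-bis(triisopropylsilyloxy)benzaldehyde
Conditions: TIPSCl (2.4 equiv), imidazole (5 equiv), DMF, 0 °C → rt
Reagents that add atoms: chlorotriisopropylsilane (2), CC(C)[Si](Cl)(C(C)C)C(C)C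
Why: Imidazole-promoted silyl ether formation (substitution at silicon) caps both phenols with bulky groups that tolerate the organolithium, the carbonylation and the amine-catalysed step and leave together with the ester in step 5; no stereocenter is involved.

Step 2
Reactants: 4 propyne; 5 geranyl bromide [(2E)-1-bromo-3,7-dimethylocta-2,6-diene]; 3 2,5-bis(triisopropylsilyloxy)benzaldehyde
Product: 8 racemic (6E)-1-[2,5-bis(triisopropylsilyloxy)phenyl]-7,11-dimethyldodeca-6,10-dien-2-yn-1-ol, via 1,3-dilithiopropyne 6 (not isolated), via lithium acetylide 7 (not isolated)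
Conditions: propyne (1.05 equiv), n-BuLi (2.1 equiv), TMEDA, Et2O–hexane, −78 °C → rt; 5 (1.0 equiv), −78 → 0 °C; 3 (0.9 equiv), THF, −78 °C; AcOH, −78 °C
Reagents that add atoms: none
Why: Double deprotonation of propyne gives the propargyl/acetylide dianion, whose more reactive propargylic carbanion is alkylated by the allylic bromide (SN2 at C1 of geranyl, E-alkene untouched), and the remaining lithium acetylide then adds to the aldehyde (acetylide 1,2-addition, cold acid quench to stop silyl migration); the carbinol is racemic, which does not matter because this carbon becomes the ketone carbon.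

Step 3
Reactants: 8 racemic propargylic alcohol; 9 carbon monoxide
Product: 11 racemic 5-[2,5-bis(triisopropylsilyloxy)phenyl]-3-[(3E)-4,8-dimethylnona-3,7-dien-1-yl]furan-2(5H)-one, via allenoic acid 10 (not isolated)
Conditions: Pd2(dba)3·CHCl3 (2 mol%), dppb (8 mol%), CO (40 atm), H2 (14 atm), CH2Cl2, 95 °C
Reagents that add atoms: carbon monoxide (9), [C-]#[O+]
Why: Palladium-catalysed cyclocarbonylation of a propargylic alcohol: zerovalent palladium ionises the benzylic propargylic C–O bond to an allenylpalladium species, CO insertion gives allenoic acid 10, and its carboxyl oxygen closes onto the benzylic allene carbon to give the 2(5H)-furanone with the chain at C3 and the new carboxyl carbon at C2; the C5 stereocenter is racemic and is erased in step 4.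

Step 4
Reactants: 11 racemic butenolide; 12 2-(trimethylsilyl)ethanol
Product: 14 2-(trimethylsilyl)ethyl (2S,5E)-2-{2-[2,5-bis(triisopropylsilyloxy)phenyl]-2-oxoethyl}-6,10-dimethylundeca-5,9-dienoate, via furan-2(3H)-one 13 (not isolated)
Conditions: quinidine- or quinine-derived 9-epi-squaramide organocatalyst 3-{[3,5-bis(trifluoromethyl)phenyl]amino}-4-[(6'-methoxycinchonan-9-yl)amino]cyclobut-3-ene-1,2-dione (10 mol%, the pseudoenantiomer that delivers the (2S)-ester), 12 (5 equiv), toluene (0.05 M), 4 Å MS, 35 °C, Ar
Reagents that add atoms: 2-(trimethylsilyl)ethanol (12), C[Si](C)(C)CCO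
Why: Proposed new method: isomerising dynamic kinetic alcoholysis of a γ-aryl butenolide, in which the quinuclidine nitrogen of the catalyst removes the benzylic, vinylogous C5–H to give an aromatic 2-oxidofuran held by the squaramide N–H bonds, kinetic C3-protonation gives enol lactone 13 whose C3–H is again acidic so that its enantiomers interconvert through the same furanolate, and the catalyst (squaramide activating the lactone C=O, quinuclidine delivering the alcohol as a general base) adds 12 to the acyl carbon of (3S)-13 faster than to (3R)-13, so the C–O bond-forming event fixes the (2S) centre while irreversible enol-to-ketone tautomerisation of the released enol drains all material through this channel (Curtin–Hammett); the closest known reaction types are the dynamic kinetic resolution of azlactones by enantioselective alcoholysis under bifunctional cinchona urea or squaramide catalysis and the amine-catalysed interconversion of β,γ- and α,β-unsaturated butenolides through their dienolates; the sense of induction cannot be predicted for this substrate class, so it is assigned on the first run, and the pseudoenantiomer of the catalyst is chosen by that trial.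

Step 5
Reactants: 14 (S)-keto ester
Product: 15 (2S,5E)-2-[2-(2,5-dihydroxyphenyl)-2-oxoethyl]-6,10-dimethylundeca-5,9-dienoic acid (target)
Conditions: TBAF (4 equiv), degassed THF, 0 °C → rt, Ar; AcOH (4 equiv)
Reagents that add atoms: none
Why: Fluoride attacks silicon, cleaving both aryl silyl ethers and fragmenting the 2-(trimethylsilyl)ethyl ester (fluoride-induced β-elimination to ethene and fluorotrimethylsilane) to the carboxylate without hydrolysis, so C2 should keep its (S) configuration, and acid quench under argon gives the hydroquinone keto acid with both trisubstituted alkenes intact.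

## Compound list

1 | 2,5-dihydroxybenzaldehyde | O=Cc1cc(O)ccc1O | starting material
2 | chlorotriisopropylsilane | CC(C)[Si](Cl)(C(C)C)C(C)C | starting material
3 | 2,5-bis(triisopropylsilyloxy)benzaldehyde | O=Cc1cc(O[Si](C(C)C)(C(C)C)C(C)C)ccc1O[Si](C(C)C)(C(C)C)C(C)C | intermediate
4 | propyne | CC#C | starting material
5 | geranyl bromide, (2E)-1-bromo-3,7-dimethylocta-2,6-diene | CC(C)=CCC/C(C)=C/CBr | starting material
6 | 1,3-dilithiopropyne | [Li]CC#C[Li] | intermediate
7 | lithium (5E)-6,10-dimethylundeca-5,9-dien-1-yn-1-ide | CC(C)=CCC/C(C)=C/CCC#C[Li] | intermediate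
8 | racemic (6E)-1-[2,5-bis(triisopropylsilyloxy)phenyl]-7,11-dimethyldodeca-6,10-dien-2-yn-1-ol | CC(C)=CCC/C(C)=C/CCC#CC(O)c1cc(O[Si](C(C)C)(C(C)C)C(C)C)ccc1O[Si](C(C)C)(C(C)C)C(C)C | intermediate
9 | carbon monoxide | [C-]#[O+] | starting material
10 | racemic 4-[2,5-bis(triisopropylsilyloxy)phenyl]-2-[(3E)-4,8-dimethylnona-3,7-dien-1-yl]buta-2,3-dienoic acid | CC(C)=CCC/C(C)=C/CCC(=C=Cc1cc(O[Si](C(C)C)(C(C)C)C(C)C)ccc1O[Si](C(C)C)(C(C)C)C(C)C)C(=O)O | intermediate
11 | racemic 5-[2,5-bis(triisopropylsilyloxy)phenyl]-3-[(3E)-4,8-dimethylnona-3,7-dien-1-yl]furan-2(5H)-one | CC(C)=CCC/C(C)=C/CCC1=CC(c2cc(O[Si](C(C)C)(C(C)C)C(C)C)ccc2O[Si](C(C)C)(C(C)C)C(C)C)OC1=O | intermediate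
12 | 2-(trimethylsilyl)ethanol | C[Si](C)(C)CCO | starting material
13 | racemising 5-[2,5-bis(triisopropylsilyloxy)phenyl]-3-[(3E)-4,8-dimethylnona-3,7-dien-1-yl]furan-2(3H)-one (enol lactone; the 3S enantiomer is the one consumed) | CC(C)=CCC/C(C)=C/CCC1C=C(c2cc(O[Si](C(C)C)(C(C)C)C(C)C)ccc2O[Si](C(C)C)(C(C)C)C(C)C)OC1=O | intermediate
14 | 2-(trimethylsilyl)ethyl (2S,5E)-2-{2-[2,5-bis(triisopropylsilyloxy)phenyl]-2-oxoethyl}-6,10-dimethylundeca-5,9-dienoate | CC(C)=CCC/C(C)=C/CC[C@@H](CC(=O)c1cc(O[Si](C(C)C)(C(C)C)C(C)C)ccc1O[Si](C(C)C)(C(C)C)C(C)C)C(=O)OCC[Si](C)(C)C | intermediate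
15 | (2S,5E)-2-[2-(2,5-dihydroxyphenyl)-2-oxoethyl]-6,10-dimethylundeca-5,9-dienoic acid | CC(C)=CCC/C(C)=C/CC[C@@H](CC(=O)c1cc(O)ccc1O)C(=O)O | target

## Step count and risk

Total steps: 5. Longest linear sequence: 5 (1 → 3 → 8 → 11 → 14 → 15).

**Step 4 (the new reaction) is the most likely to fail.** The γ-deprotonation may be slow next to the ortho-silyloxy aryl group, the enantioselectivity is untested, and dienolate dimerisation can compete. The fallback uses known chemistry, sets out from 11 and comes back at 14. Butenolide 11 is stirred with Et3N in wet THF at 40 °C; base-mediated isomerisation to the enol lactone and hydrolysis give the racemic keto acid F4. F4 is coupled with (S)-4-benzyl-1,3-oxazolidin-2-one (pivaloyl chloride, Et3N, LiCl, THF) to give two diastereomeric imides, the (2S)-imide F5 and the (2R)-imide F6, which are separated on silica. F5 is then transesterified with LiOCH2CH2Si(CH3)3 (made from 12 and n-BuLi, THF, −20 °C) to give 14 and the recovered auxiliary. This is a resolution, so at most half of the material is carried forward per pass.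

**Step 3 is the second risk.** The high-pressure cyclocarbonylation is best precedented for tertiary alkynols; the secondary, electron-rich benzylic alcohol 8 may instead undergo redox isomerisation to an enone or hydrogenolysis. The fallback sets out from 8 and comes back at 11. Trans-hydroalumination and iodination in one pot (NaAlH2(OCH2CH2OCH3)2, THF, 0 °C; then I2, −78 °C) give the Z-γ-hydroxy vinyl iodide F3. Carbonylative lactonisation at atmospheric pressure (PdCl2(PPh3)2 5 mol%, CO 1 atm, K2CO3, THF, 50 °C) then closes 11.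

**Step 2 is the third risk.** The one-pot dianion sequence can give some double alkylation or allenic product, and unreacted dianion consumes aldehyde. The fallback sets out from 5 (with 3) and comes back at 8. 1-(Trimethylsilyl)propyne is deprotonated (n-BuLi, THF, −78 °C) and alkylated with 5 to give the silyl enyne F1. K2CO3 in MeOH removes the silyl group to give the terminal enyne F2. F2 is lithiated (n-BuLi, THF, −78 °C) to acetylide 7 and added to 3 to give 8, at the cost of one extra isolated step.

## Further compounds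

F1 | step 2 | trimethyl[(5E)-6,10-dimethylundeca-5,9-dien-1-yn-1-yl]silane | CC(C)=CCC/C(C)=C/CCC#C[Si](C)(C)C
F2 | step 2 | (5E)-6,10-dimethylundeca-5,9-dien-1-yne | CC(C)=CCC/C(C)=C/CCC#C
F3 | step 3 | racemic (2Z,6E)-1-[2,5-bis(triisopropylsilyloxy)phenyl]-3-iodo-7,11-dimethyldodeca-2,6,10-trien-1-ol | CC(C)=CCC/C(C)=C/CC/C(I)=C/C(O)c1cc(O[Si](C(C)C)(C(C)C)C(C)C)ccc1O[Si](C(C)C)(C(C)C)C(C)C
F4 | step 4 | racemic (5E)-2-{2-[2,5-bis(triisopropylsilyloxy)phenyl]-2-oxoethyl}-6,10-dimethylundeca-5,9-dienoic acid | CC(C)=CCC/C(C)=C/CCC(CC(=O)c1cc(O[Si](C(C)C)(C(C)C)C(C)C)ccc1O[Si](C(C)C)(C(C)C)C(C)C)C(=O)O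
F5 | step 4 | (4S)-4-benzyl-3-[(2S,5E)-2-{2-[2,5-bis(triisopropylsilyloxy)phenyl]-2-oxoethyl}-6,10-dimethylundeca-5,9-dienoyl]-1,3-oxazolidin-2-one | CC(C)=CCC/C(C)=C/CC[C@@H](CC(=O)c1cc(O[Si](C(C)C)(C(C)C)C(C)C)ccc1O[Si](C(C)C)(C(C)C)C(C)C)C(=O)N1[C@@H](Cc2ccccc2)COC1=O
F6 | step 4 | (4S)-4-benzyl-3-[(2R,5E)-2-{2-[2,5-bis(triisopropylsilyloxy)phenyl]-2-oxoethyl}-6,10-dimethylundeca-5,9-dienoyl]-1,3-oxazolidin-2-one | CC(C)=CCC/C(C)=C/CC[C@H](CC(=O)c1cc(O[Si](C(C)C)(C(C)C)C(C)C)ccc1O[Si](C(C)C)(C(C)C)C(C)C)C(=O)N1[C@@H](Cc2ccccc2)COC1=O
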